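- Read this before you touch anything. I left you two flasks, birch and alder.

| flask | starting material | partner | second substrate | temperature | remark | time |
|---|---|---|---|---|---|---|
| red | 0.020 M | 0.054 M | 0.10 M | 80 °C | run made earlier |  |
| birch | 0.080 M | 0.0360 M | 0.0500 M | 40 °C |  | 5.0 min |
| alder | 0.020 M | 0.0360 M | 0.100 M | 80 °C |  | 5.0 min |
red run (percent of the starting material charged): time / s: target / % = 10.0: 4.0; 25.0: 9.1; 50.0: 15.6; 80.0: 21.5; 120: 24.5

(scatter of a reading: 0.3 percentage points)
* which of the two ends with the higher amount of target, in percent of the starting material charged ("neither" if they lie within 2 percentage points) (birch / alder / neither)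
* target at the end, in percent of the starting material charged, birch
* target at the end, in percent of the starting material charged, alder
- steps thought possible: starting material + partner -> target; partner -> decomposed reagent; second substrate + partner -> second product; target <-> isomer of the product
- the earlier runs do not show what temperature does; that part of a forecast is a guess

- From the first red reading I took a rate constant k of 0.0756 M⁻¹ s⁻¹, at 80 °C and as a reading with its scatter. While [partner] stays near its charge, starting material falls exponentially, the pseudo-first-order case.
- Its time constant, which I called the filling time, is the reciprocal of k[partner], and in alder this filling time was 6.12 min.  Please leave the charges as they stand, since this number belongs to them.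
- But the red run bent away from its exponential: its last 40.0 s added just 3 percentage points. I assumed that this level scales with [partner], which put alder at 16.3%.
- The runs show nothing about temperature, so for birch I made a guess of my own, a slowdown by 16.0. Its filling time became 98.0 min, far longer than the 5.0 min run, so I expected 4.97% in birch, less than in alder.
- The forecast, made apart from my reckoning, named alder, with 5% for birch on a different factor, “Guessing a 15-fold slowdown, k ≈ 0.005”, and 16% for alder as a middle value between its own 20% and 12%.

    starting material + partner → target (k = 0.0810 M⁻¹ s⁻¹, Ea = 62.0 kJ mol⁻¹)
    partner → decomposed reagent (k = 0.00130 s⁻¹, Ea = 91.0 kJ mol⁻¹)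
    second substrate + partner → second product (k = 0.00470 M⁻¹ s⁻¹, Ea = 63.0 kJ mol⁻¹)
    target ⇌ isomer of the product (K = 5.70, k = 0.00560 s⁻¹, Ea = 106 kJ mol⁻¹, ΔH = 2.00 kJ mol⁻¹)
    (constants at 80 °C)

- Alder ended at 19.3% and birch at 5.31%, so alder gave more. Alder also held 24.2% of isomer of the product at 5.00 min. Averaging alder's partner between its charge and the 41% left stretched my filling time to 8.67 min, which gives 43.8% of starting material consumed, against 43.5% in the flask. A neighbour of birch, charged with 0.032 M of starting material but the same partner, gave 5.51%.

The data are calculated on assumed constants; the scatter is artificial.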